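**Strategy.** The target is the C14–O ester of two labdane halves, and both are cut back to one C16 aldehyde, 14. The feature exploited is that ring A holds the contiguous carbons C4 (gem-dimethyl), C5 and C10 (methyl-bearing), a pattern hidden in a 1,2,2-trimethylcyclopentane whose exocyclic carbinol carbon is C5. In step 6, ionisation of mesylate 9 (this cyclopentane with a seven-carbon (Z)-allylsilane chain) moves C4 from C10 to C5. The five-membered ring thereby grows into ring A, the tertiary C10 cation is trapped by the allylsilane to close ring B, and C5, C10, C9 and the C8 methylene arise together, relayed from one CBS-set carbinol.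

Key step: step 6

Remark: labdane numbering is used for the atoms (ring A = C1–C5 and C10, ring B = C5–C10); compounds 3 to 9 are carried as both configurations of the quaternary ring carbon, because that centre becomes the planar C10 cation in step 6.

**Step 1**
Reactants: 1 1-(2-methylcyclopent-1-en-1-yl)ethan-1-one
Product: 3 1-(1,2,2-trimethylcyclopentyl)ethan-1-one (racemic), via lithium enolate 2 (not isolated)
Conditions: Me2CuLi (from MeLi, CuI), Et2O, −20 → 0 °C; then MeI (5 equiv), HMPA, THF, 0 °C → rt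
Reagents that add atoms: lithium dimethylcuprate [Li+].C[Cu-]C; iodomethane CI
Why: Cuprate conjugate addition to the tetrasubstituted enone (as with pulegone) builds the gem-dimethyl carbon and gives the regiodefined tetrasubstituted enolate, which is C-methylated in the same flask; the new quaternary centre is racemic, which is harmless because it is erased in step 6.

**Step 2**
Reactants: 3 1-(1,2,2-trimethylcyclopentyl)ethan-1-one
Product: 5 1-(1,2,2-trimethylcyclopentyl)pent-4-yn-1-one, via lithium enolate 4 (not isolated)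
Conditions: LDA, THF, −78 °C; then propargyl bromide, DMPU, −78 → 0 °C
Reagents that add atoms: 3-bromoprop-1-yne (propargyl bromide) C#CCBr
Why: Ketone enolate alkylation: 3 has enolisable hydrogens only on the acetyl methyl group, so the kinetic lithium enolate is propargylated there to add C7–C9 as a terminal alkyne; no stereocentre is formed.

**Step 3**
Reactants: 5 1-(1,2,2-trimethylcyclopentyl)pent-4-yn-1-one
Product: 6 (1S)-1-(1,2,2-trimethylcyclopentyl)pent-4-yn-1-ol
Conditions: (R)-2-methyl-CBS-oxazaborolidine (20 mol %), catecholborane, toluene, −20 °C → rt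
Reagents that add atoms: none
Why: Corey–Bakshi–Shibata reduction: the tert-alkyl group is the large substituent, so the (R)-catalyst should deliver hydride to give the (S)-carbinol in both enantiomers of 5 (reagent control), and catecholborane does not hydroborate the alkyne at this temperature.

**Step 4**
Reactants: 6 (1S)-1-(1,2,2-trimethylcyclopentyl)pent-4-yn-1-ol
Product: 8 (3Z,7S)-7-(1,2,2-trimethylcyclopentyl)-4-[(trimethylsilyl)methyl]hept-3-ene-1,7-diol, via alkenylcopper 7 (not isolated)
Conditions: Me3SiCH2MgCl (3 equiv), CuBr·SMe2 (2 equiv), Et2O/Me2S, −40 → −10 °C; then oxirane, THF, −30 → 0 °C; NH4Cl (aq)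
Reagents that add atoms: (trimethylsilyl)methylmagnesium chloride C[Si](C)(C)C[Mg]Cl; oxirane C1CO1
Why: Syn-carbocupration of the terminal alkyne by the silylmethylcopper reagent puts CH2SiMe3 on the internal carbon and copper on the terminus, and the alkenylcopper opens oxirane with retention, so C11 ends cis to CH2SiMe3 and trans to C7 (Z-allylsilane); the first equivalent of Grignard reagent only deprotonates the hydroxyl.

**Step 5**
Reactants: 8 (3Z,7S)-7-(1,2,2-trimethylcyclopentyl)-4-[(trimethylsilyl)methyl]hept-3-ene-1,7-diol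
Product: 9 (3Z,7S)-7-(1,2,2-trimethylcyclopentyl)-4-[(trimethylsilyl)methyl]hept-3-ene-1,7-diyl dimethanesulfonate
Conditions: MsCl (2.5 equiv), Et3N, CH2Cl2, −10 °C; used without chromatography
Reagents that add atoms: methanesulfonyl chloride CS(=O)(=O)Cl
Why: Mesylation through sulfene reaches the hindered neopentyl-type secondary hydroxyl as well as the primary one, with retention at the carbinol carbon because no C–O bond is broken.

**Step 6**
Reactants: 9 (3Z,7S)-7-(1,2,2-trimethylcyclopentyl)-4-[(trimethylsilyl)methyl]hept-3-ene-1,7-diyl dimethanesulfonate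
Product: 12 2-[(1S,4aS,8aS)-5,5,8a-trimethyl-2-methylidenedecahydronaphthalen-1-yl]ethyl methanesulfonate, via tertiary C10 cation 10 (not isolated), via β-silyl C8 cation 11 (not isolated)
Conditions: 2,6-lutidine (1.5 equiv), 1,1,1,3,3,3-hexafluoropropan-2-ol (HFIP, 0.01 M), 25 → 40 °C
Reagents that add atoms: none
Why: Proposed new method: ionisation of the neopentyl-type secondary mesylate in HFIP is assisted by an anti-periplanar 1,2-shift of the quaternary C(CH3)2 ring carbon (Wagner–Meerwein ring enlargement, cyclopentylcarbinyl to cyclohexyl), which gives tertiary cation 10; 10 is captured by the (Z)-allylsilane and β-silyl cation 11 loses the silyl group to leave the exocyclic methylene. The closest known reactions are the solvolytic ring enlargement of 1-(1-alkylcyclopentyl)alkyl sulfonates and the allylsilane-terminated cyclisation of 2,2,6-trimethylcyclohexyl (cyclogeranyl-type) cations to trans-decalins; running both in one flask is what is new. Ring A is closed by ring expansion of the five-membered ring (C4 migrates from C10 to C5), ring B by 6-endo-trig attack of C9 on C10. C5 is set by inversion at the carbinol carbon during the shift, so the (S)-mesylate should give (5S) from either epimer of 9, because the quaternary ring carbon becomes the planar cation. C10 and C9 follow from C5 through a chair-like transition state with the C6 tether equatorial (methyl anti to H-5, trans-decalin) and from the alkene geometry (C11 trans to C7 gives the equatorial side chain). The step needs migration of the quaternary carbon in preference to the ring CH2 or the methyl group, secured by its higher migratory aptitude and the relief of vicinal quaternary strain, and ring closure faster than proton loss or hydride shift, secured by the tethered nucleophilic allylsilane in a buffered non-nucleophilic medium in which the primary mesylate does not ionise.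

**Step 7**
Reactants: 12 2-[(1S,4aS,8aS)-5,5,8a-trimethyl-2-methylidenedecahydronaphthalen-1-yl]ethyl methanesulfonate
Product: 14 2-[(1S,4aS,8aS)-5,5,8a-trimethyl-2-methylidenedecahydronaphthalen-1-yl]acetaldehyde, via alkoxysulfonium mesylate 13 (not isolated)
Conditions: NaHCO3, NaI (cat.), DMSO, 110 °C
Reagents that add atoms: dimethyl sulfoxide CS(C)=O
Why: Kornblum oxidation: DMSO displaces the primary mesylate (iodide catalysis) and the alkoxysulfonium ion collapses with bicarbonate to the aldehyde and Me2S; the alkene and the three stereocentres are not involved.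

**Step 8**
Reactants: 15 (4R)-4-hydroxyoxolan-2-one
Product: 16 (4R)-4-[(tert-butyldimethylsilyl)oxy]oxolan-2-one
Conditions: TBSCl, imidazole, DMF, rt
Reagents that add atoms: tert-butyldimethylsilyl chloride CC(C)(C)[Si](C)(C)Cl
Why: Standard silylation of the secondary alcohol, needed so that only the aldol hydroxyl is eliminated in step 9.

**Step 9**
Reactants: 16 (4R)-4-[(tert-butyldimethylsilyl)oxy]oxolan-2-one; 14 2-[(1S,4aS,8aS)-5,5,8a-trimethyl-2-methylidenedecahydronaphthalen-1-yl]acetaldehyde
Product: 20 (3E,4R)-4-[(tert-butyldimethylsilyl)oxy]-3-{2-[(1S,4aS,8aS)-5,5,8a-trimethyl-2-methylidenedecahydronaphthalen-1-yl]ethylidene}oxolan-2-one, via lithium enolate 17 (not isolated), via lithium aldolate 18 (not isolated), via aldol mesylate 19 (not isolated)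
Conditions: LDA, THF, −78 °C; then 14; then MsCl, −78 → 0 °C; then DBU, 0 °C → rt
Reagents that add atoms: none
Why: Aldol addition of the lactone enolate to 14, mesylation of the aldolate and E1cB elimination with DBU give the α-alkylidene lactone; the E isomer (C11 trans to the lactone carbonyl) is expected as the thermodynamic product, and C14 stays (R) from 15.

**Step 10**
Reactants: 20 (3E,4R)-4-[(tert-butyldimethylsilyl)oxy]-3-{2-[(1S,4aS,8aS)-5,5,8a-trimethyl-2-methylidenedecahydronaphthalen-1-yl]ethylidene}oxolan-2-one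
Product: 21 (3E,4R)-4-hydroxy-3-{2-[(1S,4aS,8aS)-5,5,8a-trimethyl-2-methylidenedecahydronaphthalen-1-yl]ethylidene}oxolan-2-one (isocoronarin D type alcohol)
Conditions: HF·pyridine, THF/pyridine, 0 °C → rt
Reagents that add atoms: none
Why: Fluoride cleavage of the silyl ether under buffered conditions that avoid base-induced elimination or migration in the β-hydroxy-α-alkylidene lactone.

**Step 11**
Reactants: 22 methyl 4,4-dimethoxybutanoate; 14 2-[(1S,4aS,8aS)-5,5,8a-trimethyl-2-methylidenedecahydronaphthalen-1-yl]acetaldehyde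
Product: 26 methyl (2E)-2-(2,2-dimethoxyethyl)-4-[(1S,4aS,8aS)-5,5,8a-trimethyl-2-methylidenedecahydronaphthalen-1-yl]but-2-enoate, via lithium enolate 23 (not isolated), via lithium aldolate 24 (not isolated), via aldol mesylate 25 (not isolated)
Conditions: LDA, THF, −78 °C; then 14; then MsCl, −78 → 0 °C; then DBU, rt
Reagents that add atoms: none
Why: The same aldol, mesylation and E1cB elimination sequence on the ester enolate gives the trisubstituted enoate, with the E isomer (C11 trans to the ester carbonyl) favoured thermodynamically and any minor Z isomer removable by chromatography; the dimethyl acetal is inert to base.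

**Step 12**
Reactants: 26 methyl (2E)-2-(2,2-dimethoxyethyl)-4-[(1S,4aS,8aS)-5,5,8a-trimethyl-2-methylidenedecahydronaphthalen-1-yl]but-2-enoate
Product: 27 (2E)-2-(2,2-dimethoxyethyl)-4-[(1S,4aS,8aS)-5,5,8a-trimethyl-2-methylidenedecahydronaphthalen-1-yl]but-2-enoic acid
Conditions: LiOH, THF/MeOH/H2O, 40 °C; then AcOH to pH 5
Reagents that add atoms: lithium hydroxide [Li+].[OH-]
Why: Saponification of the methyl ester; the acetal survives base and the work-up at pH 5.

**Step 13**
Reactants: 27 (2E)-2-(2,2-dimethoxyethyl)-4-[(1S,4aS,8aS)-5,5,8a-trimethyl-2-methylidenedecahydronaphthalen-1-yl]but-2-enoic acid; 21 (3E,4R)-4-hydroxy-3-{2-[(1S,4aS,8aS)-5,5,8a-trimethyl-2-methylidenedecahydronaphthalen-1-yl]ethylidene}oxolan-2-one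
Product: 29 (3R,4E)-5-oxo-4-{2-[(1S,4aS,8aS)-5,5,8a-trimethyl-2-methylidenedecahydronaphthalen-1-yl]ethylidene}oxolan-3-yl (2E)-2-(2,2-dimethoxyethyl)-4-[(1S,4aS,8aS)-5,5,8a-trimethyl-2-methylidenedecahydronaphthalen-1-yl]but-2-enoate, via mixed anhydride 28 (not isolated)
Conditions: 2,4,6-trichlorobenzoyl chloride, Et3N, THF, 0 °C → rt; then 21, DMAP (0.3 equiv), toluene, rt
Reagents that add atoms: none
Why: Yamaguchi esterification: the mixed anhydride is attacked at the less hindered enoyl carbonyl by the secondary allylic C14 hydroxyl under DMAP catalysis, and O-acylation leaves the configuration at C14 untouched.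

**Step 14**
Reactants: 29 (3R,4E)-5-oxo-4-{2-[(1S,4aS,8aS)-5,5,8a-trimethyl-2-methylidenedecahydronaphthalen-1-yl]ethylidene}oxolan-3-yl (2E)-2-(2,2-dimethoxyethyl)-4-[(1S,4aS,8aS)-5,5,8a-trimethyl-2-methylidenedecahydronaphthalen-1-yl]but-2-enoate
Product: 30 (3R,4E)-5-oxo-4-{2-[(1S,4aS,8aS)-5,5,8a-trimethyl-2-methylidenedecahydronaphthalen-1-yl]ethylidene}oxolan-3-yl (2E)-2-(2-oxoethyl)-4-[(1S,4aS,8aS)-5,5,8a-trimethyl-2-methylidenedecahydronaphthalen-1-yl]but-2-enoate (CNP0274315.1)
Conditions: LiBF4, MeCN/H2O (50:1), rt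
Reagents that add atoms: water O
Why: Mild Lewis-acid-assisted hydrolysis of the dimethyl acetal releases the C15 aldehyde, while the exocyclic methylenes, the allylic ester and the lactone should remain intact.

**Compound list**

1 | 1-(2-methylcyclopent-1-en-1-yl)ethan-1-one | CC(=O)C1=C(C)CCC1 | starting material
2 | lithium 1-(2,2-dimethylcyclopentylidene)ethan-1-olate | [Li]OC(C)=C1CCCC1(C)C | intermediate (not isolated)
3 | 1-(1,2,2-trimethylcyclopentyl)ethan-1-one (racemic) | CC(=O)C1(C)CCCC1(C)C | intermediate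
4 | lithium 1-(1,2,2-trimethylcyclopentyl)ethen-1-olate | [Li]OC(=C)C1(C)CCCC1(C)C | intermediate (not isolated)
5 | 1-(1,2,2-trimethylcyclopentyl)pent-4-yn-1-one | C#CCCC(=O)C1(C)CCCC1(C)C | intermediate
6 | (1S)-1-(1,2,2-trimethylcyclopentyl)pent-4-yn-1-ol (both configurations of the ring carbon) | C#CCC[C@H](O)C1(C)CCCC1(C)C | intermediate
7 | alkenylcopper from syn-addition, as its chloromagnesium alkoxide (Cu cis to CH2SiMe3) | C[Si](C)(C)C/C(CC[C@H](O[Mg]Cl)C1(C)CCCC1(C)C)=C\[Cu] | intermediate (not isolated)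
8 | (3Z,7S)-7-(1,2,2-trimethylcyclopentyl)-4-[(trimethylsilyl)methyl]hept-3-ene-1,7-diol | C[Si](C)(C)C/C(CC[C@H](O)C1(C)CCCC1(C)C)=C\CCO | intermediate
9 | (3Z,7S)-7-(1,2,2-trimethylcyclopentyl)-4-[(trimethylsilyl)methyl]hept-3-ene-1,7-diyl dimethanesulfonate | C[Si](C)(C)C/C(CC[C@H](OS(C)(=O)=O)C1(C)CCCC1(C)C)=C\CCOS(C)(=O)=O | intermediate
10 | ring-expanded tertiary C10 cation (1,3,3-trimethylcyclohexyl cation with the allylsilane chain on C5, C5 configured as in 12) | C[C+]1CCCC(C)(C)[C@@H]1CC/C(C[Si](C)(C)C)=C/CCOS(C)(=O)=O | intermediate (not isolated)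
11 | bicyclic β-silyl C8 cation (trans-decalin, configured as in 12) | C[Si](C)(C)C[C+]1CC[C@H]2C(C)(C)CCC[C@]2(C)[C@H]1CCOS(C)(=O)=O | intermediate (not isolated)
12 | 2-[(1S,4aS,8aS)-5,5,8a-trimethyl-2-methylidenedecahydronaphthalen-1-yl]ethyl methanesulfonate | C=C1CC[C@H]2C(C)(C)CCC[C@]2(C)[C@H]1CCOS(C)(=O)=O | intermediate
13 | dimethyl{2-[(1S,4aS,8aS)-5,5,8a-trimethyl-2-methylidenedecahydronaphthalen-1-yl]ethoxy}sulfonium methanesulfonate | C=C1CC[C@H]2C(C)(C)CCC[C@]2(C)[C@H]1CCO[S+](C)C.CS(=O)(=O)[O-] | intermediate (not isolated)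
14 | 2-[(1S,4aS,8aS)-5,5,8a-trimethyl-2-methylidenedecahydronaphthalen-1-yl]acetaldehyde | C=C1CC[C@H]2C(C)(C)CCC[C@]2(C)[C@H]1CC=O | intermediate
15 | (4R)-4-hydroxyoxolan-2-one ((R)-3-hydroxy-γ-butyrolactone) | O[C@H]1COC(=O)C1 | starting material
16 | (4R)-4-[(tert-butyldimethylsilyl)oxy]oxolan-2-one | CC(C)(C)[Si](C)(C)O[C@H]1COC(=O)C1 | intermediate
17 | lithium enolate of 16 | CC(C)(C)[Si](C)(C)O[C@H]1COC(O[Li])=C1 | intermediate (not isolated)
18 | lithium aldolate of 16 and 14 (mixture at C12 and C13) | CC(C)(C)[Si](C)(C)O[C@H]1COC(=O)C1C(O[Li])C[C@H]1C(=C)CC[C@H]2C(C)(C)CCC[C@]12C | intermediate (not isolated)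
19 | mesylate of the aldol from 16 and 14 (mixture at C12 and C13) | CC(C)(C)[Si](C)(C)O[C@H]1COC(=O)C1C(OS(C)(=O)=O)C[C@H]1C(=C)CC[C@H]2C(C)(C)CCC[C@]12C | intermediate (not isolated)
20 | (3E,4R)-4-[(tert-butyldimethylsilyl)oxy]-3-{2-[(1S,4aS,8aS)-5,5,8a-trimethyl-2-methylidenedecahydronaphthalen-1-yl]ethylidene}oxolan-2-one | CC(C)(C)[Si](C)(C)O[C@H]1COC(=O)/C1=C/C[C@H]1C(=C)CC[C@H]2C(C)(C)CCC[C@]12C | intermediate
21 | (3E,4R)-4-hydroxy-3-{2-[(1S,4aS,8aS)-5,5,8a-trimethyl-2-methylidenedecahydronaphthalen-1-yl]ethylidene}oxolan-2-one | O[C@H]1COC(=O)/C1=C/C[C@H]1C(=C)CC[C@H]2C(C)(C)CCC[C@]12C | intermediate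
22 | methyl 4,4-dimethoxybutanoate | COC(=O)CCC(OC)OC | starting material
23 | lithium enolate of 22 | COC(O[Li])=CCC(OC)OC | intermediate (not isolated)
24 | lithium aldolate of 22 and 14 (mixture at C12 and C13) | COC(=O)C(CC(OC)OC)C(O[Li])C[C@H]1C(=C)CC[C@H]2C(C)(C)CCC[C@]12C | intermediate (not isolated)
25 | mesylate of the aldol from 22 and 14 (mixture at C12 and C13) | COC(=O)C(CC(OC)OC)C(OS(C)(=O)=O)C[C@H]1C(=C)CC[C@H]2C(C)(C)CCC[C@]12C | intermediate (not isolated)
26 | methyl (2E)-2-(2,2-dimethoxyethyl)-4-[(1S,4aS,8aS)-5,5,8a-trimethyl-2-methylidenedecahydronaphthalen-1-yl]but-2-enoate | C=C1CC[C@H]2C(C)(C)CCC[C@]2(C)[C@H]1C/C=C(\CC(OC)OC)C(=O)OC | intermediate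
27 | (2E)-2-(2,2-dimethoxyethyl)-4-[(1S,4aS,8aS)-5,5,8a-trimethyl-2-methylidenedecahydronaphthalen-1-yl]but-2-enoic acid | C=C1CC[C@H]2C(C)(C)CCC[C@]2(C)[C@H]1C/C=C(\CC(OC)OC)C(=O)O | intermediate
28 | mixed anhydride of 27 with 2,4,6-trichlorobenzoic acid | C=C1CC[C@H]2C(C)(C)CCC[C@]2(C)[C@H]1C/C=C(\CC(OC)OC)C(=O)OC(=O)c1c(Cl)cc(Cl)cc1Cl | intermediate (not isolated)
29 | (3R,4E)-5-oxo-4-{2-[(1S,4aS,8aS)-5,5,8a-trimethyl-2-methylidenedecahydronaphthalen-1-yl]ethylidene}oxolan-3-yl (2E)-2-(2,2-dimethoxyethyl)-4-[(1S,4aS,8aS)-5,5,8a-trimethyl-2-methylidenedecahydronaphthalen-1-yl]but-2-enoate | C=C1CC[C@H]2C(C)(C)CCC[C@]2(C)[C@H]1C/C=C(\CC(OC)OC)C(=O)O[C@H]1COC(=O)/C1=C/C[C@H]1C(=C)CC[C@H]2C(C)(C)CCC[C@]12C | intermediate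
30 | (3R,4E)-5-oxo-4-{2-[(1S,4aS,8aS)-5,5,8a-trimethyl-2-methylidenedecahydronaphthalen-1-yl]ethylidene}oxolan-3-yl (2E)-2-(2-oxoethyl)-4-[(1S,4aS,8aS)-5,5,8a-trimethyl-2-methylidenedecahydronaphthalen-1-yl]but-2-enoate (CNP0274315.1) | C=C1CC[C@H]2C(C)(C)CCC[C@]2(C)[C@H]1C/C=C(\CC=O)C(=O)O[C@H]1COC(=O)/C1=C/C[C@H]1C(=C)CC[C@H]2C(C)(C)CCC[C@]12C | target

**Step count.** Total: 14 steps. Longest linear sequence: 11 steps (steps 1–7, 9, 10, 13, 14; the branch through steps 11 and 12 is equally long).

**Steps most likely to fail**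

1. Step 6 (proposed new method). The ring-expanded cation may collapse by proton loss, hydride shift or methyl shift before ring B closes, a ring bond other than C4–C10 may migrate, or ionisation may be too slow next to the allylsilane. The fallback separates ring expansion and ring closure into known reactions; it sets out from 6 and comes back at 12.
   - Alkynol 6 is mesylated (MsCl, Et3N, CH2Cl2) to (1S)-1-(1,2,2-trimethylcyclopentyl)pent-4-yn-1-yl methanesulfonate F1.
   - Buffered solvolysis (2,6-lutidine, 2,2,2-trifluoroethanol/H2O 7:3, 50 °C) effects the Wagner–Meerwein ring enlargement with water capture, since the terminal alkyne is a poor π-nucleophile, to give (2S)-2-(but-3-yn-1-yl)-1,3,3-trimethylcyclohexan-1-ol F2.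
   - The carbocupration and oxirane trapping of step 4 then give (3Z)-6-[(1S)-2-hydroxy-2,6,6-trimethylcyclohexyl]-4-[(trimethylsilyl)methyl]hex-3-en-1-ol F3.
   - Selective mesylation of the primary hydroxyl (MsCl 1.05 equiv, Et3N, −20 °C) gives (3Z)-6-[(1S)-2-hydroxy-2,6,6-trimethylcyclohexyl]-4-[(trimethylsilyl)methyl]hex-3-en-1-yl methanesulfonate F4.
   - Ionisation of the tertiary alcohol with SnCl4 (CH2Cl2, −78 °C) triggers the allylsilane-terminated cyclisation to 12.

2. Step 4. The silylmethylcopper reagent may add sluggishly in the presence of the magnesium alkoxide, or the alkenylcopper may open oxirane incompletely. The fallback builds the same Z-allylsilane from a dihydrofuran; it sets out from 3 and comes back at 8.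
   - Ketone 3 is α-methylenated (paraformaldehyde, N-methylanilinium trifluoroacetate, THF, reflux) to 1-(1,2,2-trimethylcyclopentyl)prop-2-en-1-one F5.
   - Conjugate addition of lithium bis(4,5-dihydrofuran-2-yl)cuprate (from 2,3-dihydrofuran, t-BuLi, CuI; TMSCl, THF, −78 °C) gives 3-(4,5-dihydrofuran-2-yl)-1-(1,2,2-trimethylcyclopentyl)propan-1-one F6.
   - Reduction as in step 3 gives (1S)-3-(4,5-dihydrofuran-2-yl)-1-(1,2,2-trimethylcyclopentyl)propan-1-ol F7.
   - Nickel-catalysed ring-opening coupling with Me3SiCH2MgCl (NiCl2(PPh3)2 5 mol %, toluene, reflux) replaces the ring oxygen by CH2SiMe3 with retention of alkene geometry and gives diol 8.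

3. Step 1. C-methylation of the hindered tetrasubstituted enolate may be slow, allowing proton transfer and methylation on the acetyl methyl group instead. The fallback makes the quaternary centre where no regiochemical choice exists; it sets out from 1 and comes back at 3.
   - Me2CuLi addition to 1 with protic work-up gives 1-(2,2-dimethylcyclopentyl)ethan-1-one F8.
   - Haloform cleavage (NaOBr, dioxane/H2O, 0 °C) gives 2,2-dimethylcyclopentane-1-carboxylic acid F9.
   - The carboxylate dianion (LDA 2.2 equiv, THF/HMPA) is methylated with MeI to 1,2,2-trimethylcyclopentane-1-carboxylic acid F10.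
   - MeLi (2.2 equiv, Et2O, 0 °C) converts F10 into methyl ketone 3.

**Further compounds**

F1 | step 6 | (1S)-1-(1,2,2-trimethylcyclopentyl)pent-4-yn-1-yl methanesulfonate | C#CCC[C@H](OS(C)(=O)=O)C1(C)CCCC1(C)C
F2 | step 6 | (2S)-2-(but-3-yn-1-yl)-1,3,3-trimethylcyclohexan-1-ol | CC1(O)CCCC(C)(C)[C@@H]1CCC#C
F3 | step 6 | (3Z)-6-[(1S)-2-hydroxy-2,6,6-trimethylcyclohexyl]-4-[(trimethylsilyl)methyl]hex-3-en-1-ol | CC1(O)CCCC(C)(C)[C@@H]1CC/C(C[Si](C)(C)C)=C/CCO
F4 | step 6 | (3Z)-6-[(1S)-2-hydroxy-2,6,6-trimethylcyclohexyl]-4-[(trimethylsilyl)methyl]hex-3-en-1-yl methanesulfonate | CC1(O)CCCC(C)(C)[C@@H]1CC/C(C[Si](C)(C)C)=C/CCOS(C)(=O)=O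
F5 | step 4 | 1-(1,2,2-trimethylcyclopentyl)prop-2-en-1-one | C=CC(=O)C1(C)CCCC1(C)C
F6 | step 4 | 3-(4,5-dihydrofuran-2-yl)-1-(1,2,2-trimethylcyclopentyl)propan-1-one | O=C(CCC1=CCCO1)C1(C)CCCC1(C)C
F7 | step 4 | (1S)-3-(4,5-dihydrofuran-2-yl)-1-(1,2,2-trimethylcyclopentyl)propan-1-ol | O1CCC=C1CC[C@H](O)C1(C)CCCC1(C)C
F8 | step 1 | 1-(2,2-dimethylcyclopentyl)ethan-1-one | CC(=O)C1CCCC1(C)C
F9 | step 1 | 2,2-dimethylcyclopentane-1-carboxylic acid | OC(=O)C1CCCC1(C)C
F10 | step 1 | 1,2,2-trimethylcyclopentane-1-carboxylic acid | OC(=O)C1(C)CCCC1(C)C
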